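## Retrosynthetic overview

1. The methoxy oxygen on ring A is traced back to a C–B bond: O-methylation and C–B oxidation lead back to arylboronate 17.
2. Ring A is numbered C1 (O-aryl), C2 (OMe), C3 (H), C4–C6 (Br). Its H/Br/Br/Br run on C3–C6 is the C6–C3 chain of 3,4,5-tribromo-2-pyrone 3. The adjacent oxygenated pair C1/C2 is an alkyne whose carbons carry the aryloxy group and boron (15). Cutting C1–C6 and C2–C3 (Diels–Alder, then loss of CO2) is the key disconnection.
3. Alkynylboronate 15 is made from 2,4-dibromophenol (ring B, bought with both bromines) through the vinyl ether, the 2-bromovinyl ether and the ethynyl ether. Pyrone 3 is made from 4-hydroxy-2-pyrone by dibromination and OH-to-Br exchange.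
4. Ring order: ring B is purchased, the pyrone ring is purchased and sacrificed, and ring A is the only ring formed (step 8).

Key step: step 8

Assumption: 4-hydroxy-2H-pyran-2-one (1) is taken as purchasable. Bromovinyl ether 9 is drawn as the Z isomer, the geometry expected to predominate from the dehydrobromination; any E isomer or 1-bromovinyl regioisomer is carried along, since each can give the same alkyne in step 6.

## Route

Step 1
Reactants: 1 4-hydroxy-2H-pyran-2-one
Product: 2 3,5-dibromo-4-hydroxy-2H-pyran-2-one
Conditions: Br2 (2.1 equiv), AcOH, rt then 50 °C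
Reagents that add atoms: bromine, BrBr
Why: Electrophilic enol bromination should take C3 and then C5, the two α-carbons flanking the C4 hydroxyl, while C6 is not nucleophilic and stays C–H.

Step 2
Reactants: 2 3,5-dibromo-4-hydroxy-2H-pyran-2-one
Product: 3 3,4,5-tribromo-2H-pyran-2-one
Conditions: POBr3 (1.5 equiv), DMF (cat.), toluene, 90 °C
Reagents that add atoms: phosphoryl bromide, O=P(Br)(Br)Br
Why: Deoxybromination of a vinylogous acid, in which O-phosphorylation makes the C4 oxygen a leaving group and bromide replaces it by addition–elimination at C4, as in the conversion of 4-hydroxy-2-pyrones into 4-bromo-2-pyrones.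

Step 3
Reactants: 4 2,4-dibromophenol; 5 1,2-dibromoethane (5 equiv)
Product: 6 2,4-dibromo-1-(2-bromoethoxy)benzene
Conditions: K2CO3, MeCN, reflux
Reagents that add atoms: none
Why: Williamson ether synthesis of an acidic phenol with a primary bromide, the excess of dibromide suppressing double alkylation.

Step 4
Reactants: 6 2,4-dibromo-1-(2-bromoethoxy)benzene
Product: 7 2,4-dibromo-1-(ethenyloxy)benzene
Conditions: KOt-Bu (1.5 equiv), THF, 0 °C to rt
Reagents that add atoms: none
Why: E2 dehydrobromination of a 2-bromoethyl aryl ether by a bulky alkoxide gives the aryl vinyl ether, and the aryl bromides are inert to this base at room temperature.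

Step 5
Reactants: 7 2,4-dibromo-1-(ethenyloxy)benzene
Product: 9 2,4-dibromo-1-{[(Z)-2-bromoethenyl]oxy}benzene, via 1,2-dibromoethyl ether 8 (not isolated)
Conditions: Br2 (1.0 equiv), CH2Cl2, −78 °C; then DBU (1.5 equiv), −78 °C to rt
Reagents that add atoms: bromine, BrBr
Why: Bromine adds to the enol ether double bond far faster than it substitutes the deactivated ring B, and base-induced dehydrobromination then expels the labile α-bromo ether bromide together with a proton of the CH2Br group to give the 2-bromovinyl ether.

Step 6
Reactants: 9 2,4-dibromo-1-{[(Z)-2-bromoethenyl]oxy}benzene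
Product: 11 2,4-dibromo-1-(ethynyloxy)benzene, via sodium acetylide 10 (not isolated)
Conditions: NaN(SiMe3)2 (2.2 equiv), THF, −78 to 0 °C; sat. aq. NH4Cl
Reagents that add atoms: none
Why: Anti E2 elimination of the proton on the oxygen-bearing carbon and the trans bromide by a hindered silylamide, which neither exchanges aryl bromides nor metalates ring B, should give the ynol ether, held as its acetylide until the quench.

Step 7
Reactants: 11 2,4-dibromo-1-(ethynyloxy)benzene; 12 2-isopropoxy-4,4,5,5-tetramethyl-1,3,2-dioxaborolane
Product: 15 2-[(2,4-dibromophenoxy)ethynyl]-4,4,5,5-tetramethyl-1,3,2-dioxaborolane, via lithium acetylide 13 (not isolated), via lithium alkynyl(isopropoxy)borate 14 (not isolated)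
Conditions: LiN(i-Pr)2 (1.0 equiv), THF, −78 °C; 12, −78 °C; HCl (2 M in Et2O, 2.0 equiv), −78 °C to rt
Reagents that add atoms: none
Why: Standard alkynylboronate synthesis (acetylide, borate complex, release with anhydrous HCl), using an amide base in place of an alkyllithium so that no bromine–lithium exchange occurs on ring B.

Step 8
Reactants: 15 2-[(2,4-dibromophenoxy)ethynyl]-4,4,5,5-tetramethyl-1,3,2-dioxaborolane; 3 3,4,5-tribromo-2H-pyran-2-one
Product: 17 2-[3,4,5-tribromo-2-(2,4-dibromophenoxy)phenyl]-4,4,5,5-tetramethyl-1,3,2-dioxaborolane, via bridged lactone 16 (not isolated)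
Conditions: o-xylene (degassed), 140 °C, sealed tube, argon
Reagents that add atoms: none
Why: The alkyne carbon remote from oxygen, which carries boron, is the nucleophilic terminus of the ynol ether and should bond to C6 of the electron-poor tribromopyrone while the oxygen-bearing carbon bonds to C3, in an asynchronous inverse-demand Diels–Alder reaction. Ring A is closed by this intermolecular [4+2] cycloaddition as the six-membered carbocycle of bridged lactone 16, with the ring bonds C1–C6 and C2–C3 formed in the one step. Lactone 16 then loses CO2 by retro-[4+2] at the reaction temperature and aromatises directly, so no elimination step exists that could expel the aryloxide or the boryl group. The closest known reactions are the thermal cycloadditions of 2-pyrones with alkynyl pinacolboronates that give arylboronates, and those of 3-bromo- and 3,5-dibromo-2-pyrones with enol ethers, where the oxygen-bearing carbon ends next to C3. The two bridgehead stereocentres of 16 are transient and vanish on aromatisation, so no stereocontrol is needed. The selectivity required is regiochemical (aryloxy carbon beside C–Br, boron carbon beside C–H); the oxygen lone pair, which outweighs the weak acceptor effect of the pinacolboryl group, secures it electronically, and sterically the bulky boronate sits beside the unsubstituted C6 and away from C3–Br.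

Step 9
Reactants: 17 2-[3,4,5-tribromo-2-(2,4-dibromophenoxy)phenyl]-4,4,5,5-tetramethyl-1,3,2-dioxaborolane
Product: 18 3,4,5-tribromo-2-(2,4-dibromophenoxy)phenol
Conditions: H2O2 (30% aq.), NaOH (1 equiv), THF, 0 °C to rt; aq. NH4Cl
Reagents that add atoms: hydrogen peroxide, OO
Why: Oxidation of an arylboronate by hydroperoxide, in which the aryl group migrates from boron to oxygen at the same carbon, should place the hydroxyl at C2 without touching the aryl bromides.

Step 10
Reactants: 18 3,4,5-tribromo-2-(2,4-dibromophenoxy)phenol
Product: 19 1,2,3-tribromo-4-(2,4-dibromophenoxy)-5-methoxybenzene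
Conditions: MeI, K2CO3, DMF, rt
Reagents that add atoms: iodomethane, CI
Why: Williamson O-methylation of the only acidic site gives the target.

## Compound list

1 | 4-hydroxy-2H-pyran-2-one | O=C1C=C(O)C=CO1 | starting material
2 | 3,5-dibromo-4-hydroxy-2H-pyran-2-one | O=C1OC=C(Br)C(O)=C1Br | intermediate
3 | 3,4,5-tribromo-2H-pyran-2-one | O=C1OC=C(Br)C(Br)=C1Br | intermediate
4 | 2,4-dibromophenol | Oc1ccc(Br)cc1Br | starting material
5 | 1,2-dibromoethane | BrCCBr | starting material
6 | 2,4-dibromo-1-(2-bromoethoxy)benzene | BrCCOc1ccc(Br)cc1Br | intermediate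
7 | 2,4-dibromo-1-(ethenyloxy)benzene | C=COc1ccc(Br)cc1Br | intermediate
8 | 2,4-dibromo-1-(1,2-dibromoethoxy)benzene (racemic) | BrCC(Br)Oc1ccc(Br)cc1Br | intermediate
9 | 2,4-dibromo-1-{[(Z)-2-bromoethenyl]oxy}benzene | Br/C=C\Oc1ccc(Br)cc1Br | intermediate
10 | sodium (2,4-dibromophenoxy)acetylide | [Na+].[C-]#COc1ccc(Br)cc1Br | intermediate
11 | 2,4-dibromo-1-(ethynyloxy)benzene | C#COc1ccc(Br)cc1Br | intermediate
12 | 2-isopropoxy-4,4,5,5-tetramethyl-1,3,2-dioxaborolane | CC(C)OB1OC(C)(C)C(C)(C)O1 | starting material
13 | lithium (2,4-dibromophenoxy)acetylide | [Li+].[C-]#COc1ccc(Br)cc1Br | intermediate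
14 | lithium [(2,4-dibromophenoxy)ethynyl](isopropoxy)(pinacolato)borate | [Li+].CC(C)O[B-]1(C#COc2ccc(Br)cc2Br)OC(C)(C)C(C)(C)O1 | intermediate
15 | 2-[(2,4-dibromophenoxy)ethynyl]-4,4,5,5-tetramethyl-1,3,2-dioxaborolane | CC1(C)OB(OC1(C)C)C#COc1ccc(Br)cc1Br | intermediate
16 | 4,7,8-tribromo-5-(2,4-dibromophenoxy)-6-(4,4,5,5-tetramethyl-1,3,2-dioxaborolan-2-yl)-2-oxabicyclo[2.2.2]octa-5,7-dien-3-one (racemic) | O=C1OC2C(Br)=C(Br)C1(Br)C(Oc1ccc(Br)cc1Br)=C2B1OC(C)(C)C(C)(C)O1 | intermediate
17 | 2-[3,4,5-tribromo-2-(2,4-dibromophenoxy)phenyl]-4,4,5,5-tetramethyl-1,3,2-dioxaborolane | CC1(C)OB(OC1(C)C)c1cc(Br)c(Br)c(Br)c1Oc1ccc(Br)cc1Br | intermediate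
18 | 3,4,5-tribromo-2-(2,4-dibromophenoxy)phenol | Oc1cc(Br)c(Br)c(Br)c1Oc1ccc(Br)cc1Br | intermediate
19 | 1,2,3-tribromo-4-(2,4-dibromophenoxy)-5-methoxybenzene | COc1cc(Br)c(Br)c(Br)c1Oc1ccc(Br)cc1Br | target

## Step count and risks

Total step count: 10. Longest linear sequence: 8 steps (steps 3 to 10, from 2,4-dibromophenol).

**Step 8 (key cycloaddition).** The disubstituted, only moderately electron-rich alkyne may add too slowly to the hindered pyrone, the alkynyl C–B bond may be lost by protodeboronation at the temperature needed, or regiocontrol may erode.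
Fallback, setting out from alkyne 11 and returning at phenol 18: silicon replaces boron as the masked oxygen. Alkyne 11 would be lithiated as in step 7 (LiN(i-Pr)2, THF, −78 °C) and silylated with Me3SiCl to [(2,4-dibromophenoxy)ethynyl]trimethylsilane F1. This ynol ether is thermally robust and, lacking the acceptor at boron, the more nucleophilic dienophile. Heated with pyrone 3 (o-xylene, 140–160 °C), it should add in the same sense through the silyl-substituted bridged lactone F2 and, after loss of CO2, give [3,4,5-tribromo-2-(2,4-dibromophenoxy)phenyl]trimethylsilane F3. Ipso-borodesilylation with BBr3 (CH2Cl2, 0 °C to rt), an electrophilic substitution at the silicon-bearing carbon ortho to the aryloxy group, would give dibromo[3,4,5-tribromo-2-(2,4-dibromophenoxy)phenyl]borane F4. This is oxidised in the same flask with NaOH/H2O2 to phenol 18.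

**Step 6 (ynol ether formation).** The base may remove the proton next to bromine and expel 2,4-dibromophenoxide instead of bromide, and the free aryloxyacetylene may oligomerise during isolation.
Fallback, setting out from phenol 4 and returning at boronate 15: the alkyne is built from a substrate in which only bromide can leave. Phenol 4 would be formylated (HCO2H, DCC, CH2Cl2, 0 °C) to 2,4-dibromophenyl formate F5. Ramirez dibromo-olefination (CBr4, PPh3, CH2Cl2, 0 °C) would convert it into 2,4-dibromo-1-[(2,2-dibromoethenyl)oxy]benzene F6, whose single vinylic hydrogen sits on the oxygen-bearing carbon. E2 elimination with NaN(SiMe3)2 (THF, −78 °C) should then give 2,4-dibromo-1-[(bromoethynyl)oxy]benzene F7. Bromine–magnesium exchange at the sp carbon with i-PrMgCl·LiCl at −78 °C, far faster than exchange at the aryl bromides, would give [(2,4-dibromophenoxy)ethynyl]magnesium chloride F8. This is trapped with boronate 12 as the chloromagnesium borate F9 and released with HCl in Et2O to give 15, so the terminal alkyne 11 is never handled.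

**Step 2 (hydroxyl-to-bromine exchange).** Ring opening and tar formation under hot POBr3, or incomplete exchange at the doubly flanked C4, may prevail.
Fallback, setting out from 2 and returning at 3: activation and displacement are separated. Treatment of 2 with Tf2O and pyridine (CH2Cl2, −78 to 0 °C) would give 3,5-dibromo-2-oxo-2H-pyran-4-yl trifluoromethanesulfonate F10. LiBr (acetone or MeCN, rt to 50 °C) should then replace the triflate by addition–elimination at C4 under mild, non-acidic conditions to give 3.

## Further compounds

F1 | step 8 | [(2,4-dibromophenoxy)ethynyl]trimethylsilane | C[Si](C)(C)C#COc1ccc(Br)cc1Br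
F2 | step 8 | 4,7,8-tribromo-5-(2,4-dibromophenoxy)-6-(trimethylsilyl)-2-oxabicyclo[2.2.2]octa-5,7-dien-3-one (racemic) | O=C1OC2C(Br)=C(Br)C1(Br)C(Oc1ccc(Br)cc1Br)=C2[Si](C)(C)C
F3 | step 8 | [3,4,5-tribromo-2-(2,4-dibromophenoxy)phenyl]trimethylsilane | C[Si](C)(C)c1cc(Br)c(Br)c(Br)c1Oc1ccc(Br)cc1Br
F4 | step 8 | dibromo[3,4,5-tribromo-2-(2,4-dibromophenoxy)phenyl]borane | BrB(Br)c1cc(Br)c(Br)c(Br)c1Oc1ccc(Br)cc1Br
F5 | step 6 | 2,4-dibromophenyl formate | O=COc1ccc(Br)cc1Br
F6 | step 6 | 2,4-dibromo-1-[(2,2-dibromoethenyl)oxy]benzene | BrC(Br)=COc1ccc(Br)cc1Br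
F7 | step 6 | 2,4-dibromo-1-[(bromoethynyl)oxy]benzene | BrC#COc1ccc(Br)cc1Br
F8 | step 6 | [(2,4-dibromophenoxy)ethynyl]magnesium chloride | Cl[Mg]C#COc1ccc(Br)cc1Br
F9 | step 6 | chloromagnesium [(2,4-dibromophenoxy)ethynyl](isopropoxy)(pinacolato)borate | CC(C)O[B-]1(C#COc2ccc(Br)cc2Br)OC(C)(C)C(C)(C)O1.[Mg+]Cl
F10 | step 2 | 3,5-dibromo-2-oxo-2H-pyran-4-yl trifluoromethanesulfonate | O=C1OC=C(Br)C(OS(=O)(=O)C(F)(F)F)=C1Br
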